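The C40 chain is cut at the disubstituted double bonds C11=C12 and C11′=C12′: a C10 bis-phosphonate joins an ε-C15 dienal and a furanoid C15 enal by two Horner–Wadsworth–Emmons reactions. The dienal comes from a Julia olefination at C7′=C8′ of an α-cyclogeranyl sulfone, the product of the key step, which exploits the ε-ring pattern: stereocentre C6′ between gem-dimethyl C1′ and the C4′=C5′ alkene. In one operation a chiral Brønsted acid turns the acyclic C10 diene geranyl phenyl sulfone into this ring, forming C1′–C6′, setting C6′ as R and placing the ring alkene. C5 and C8 come from a Sharpless epoxidation and allene-to-dihydrofuran chirality transfer.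

Key step: step 2

Remark: atom labels follow carotenoid numbering (unprimed: furanoid half; primed: ε half); the C5 acetal-aldehyde, the C10 dialdehyde, β-cyclocitral and but-2-yn-1-ol are taken as catalogue chemicals, and the antipode of the chiral acid in step 2 is fixed in the first run by comparison with the resolved sample of the fallback.

Step 1
Reactants: 1 geranyl bromide ((2E)-1-bromo-3,7-dimethylocta-2,6-diene); 2 sodium benzenesulfinate
Product: 3 geranyl phenyl sulfone ((2E)-3,7-dimethylocta-2,6-dien-1-yl phenyl sulfone)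
Conditions: DMF, rt
Reagents that add atoms: none
Why: SN2 S-alkylation of the sulfinate by the primary allylic bromide (sulfone synthesis from a sulfinate salt) should give the allylic sulfone with the 2E geometry intact.

Step 2
Reactants: 3 geranyl phenyl sulfone
Product: 4 (R)-α-cyclogeranyl phenyl sulfone ({[(1R)-2,6,6-trimethylcyclohex-2-en-1-yl]methyl} phenyl sulfone)
Conditions: chiral confined imidodiphosphorimidate Brønsted acid (5 mol %), (CF3)3COH–CHCl3, −40 °C
Reagents that add atoms: none
Why: Proposed new method: The confined chiral acid protonates the electron-rich terminal C1′=C2′ alkene (the C5′=C6′ alkene is deactivated inductively by the allylic sulfonyl group), C6′ of that internal alkene attacks the tertiary C1′ cation in a chair-like fold, and the C5′ cation loses the C4′ proton to the catalyst anion, which regenerates the acid. The closest known reaction type is the catalytic enantioselective proton-initiated polyene cyclisation with confined or Lewis-acid-assisted chiral Brønsted acids, shown for polyenes terminated by a hydroxyl or arene nucleophile but not for an elimination-terminated monocyclisation of an allylic sulfone. The six-membered ε-ring closes in the 6-endo-trig mode through the new C1′–C6′ bond. C6′ is set under catalyst control, by the face of the C5′=C6′ alkene that the chiral ion pair presents to C1′, and the catalyst antipode is chosen to give R. The step needs enantioface selection and α-selective proton loss (C4′–H, not C6′–H or C18′–H): the 2E geometry and the chair fold place the sulfonylmethyl group equatorial, the sulfonyl oxygen atoms give the acid a hydrogen-bond anchor, the confined anion is the only base, and low temperature should keep the product alkene from being re-protonated.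

Step 3
Reactants: 4 (R)-α-cyclogeranyl phenyl sulfone; 5 (2E)-4,4-dimethoxy-2-methylbut-2-enal
Product: 8 (3E)-5,5-dimethoxy-3-methyl-1-(phenylsulfonyl)-1-[(1R)-2,6,6-trimethylcyclohex-2-en-1-yl]pent-3-en-2-yl acetate (C7′/C8′ diastereomer mixture), via lithiated sulfone 6 (not isolated), via lithium alkoxide 7 (not isolated)
Conditions: n-BuLi, THF, −78 °C; then 5; then Ac2O, −78 °C → rt
Reagents that add atoms: acetic anhydride, CC(=O)OC(C)=O
Why: Addition of the α-sulfonyl carbanion to the aldehyde of 5 and O-acetylation in the same flask form the β-acetoxy sulfone (first stage of a Julia–Lythgoe olefination); the C6′ proton is not acidic, so the centre set in step 2 is untouched.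

Step 4
Reactants: 8 β-acetoxy sulfone
Product: 9 (6R)-6-[(1E,3E)-5,5-dimethoxy-3-methylpenta-1,3-dien-1-yl]-1,5,5-trimethylcyclohex-1-ene
Conditions: 6% Na(Hg), Na2HPO4, THF–MeOH, −20 °C
Reagents that add atoms: none
Why: Reductive elimination of the β-acetoxy sulfone with sodium amalgam (second stage of the Julia–Lythgoe olefination) forms C7′=C8′ with the usual strong E preference, and the ring alkene, the acetal and C6′ are inert to the reductant.

Step 5
Reactants: 9 dienyl acetal
Product: 10 (2E,4E)-3-methyl-5-[(1R)-2,6,6-trimethylcyclohex-2-en-1-yl]penta-2,4-dienal (ε-C15 dienal)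
Conditions: PPTS (cat.), acetone–H2O, rt
Reagents that add atoms: water, O
Why: Acid-catalysed hydrolysis of the allylic dimethyl acetal (acetal cleavage) is fast under conditions too mild to move the C4′=C5′ bond into conjugation or to touch C6′.

Step 6
Reactants: 11 (2E,4E,6E)-2,7-dimethylocta-2,4,6-trienedial
Product: 12 (2E,4E,6E)-2,7-dimethylocta-2,4,6-triene-1,8-diol
Conditions: NaBH4, MeOH–THF, 0 °C
Reagents that add atoms: none
Why: Borohydride 1,2-reduction of the two enal carbonyl groups (carbonyl reduction) should give the allylic diol with the triene geometry unchanged.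

Step 7
Reactants: 12 C10 diol
Product: 13 (2E,4E,6E)-1,8-dibromo-2,7-dimethylocta-2,4,6-triene
Conditions: PBr3, pyridine (cat.), Et2O, −10 °C, dark
Reagents that add atoms: phosphorus tribromide, BrP(Br)Br
Why: Substitution of the primary allylic hydroxyl groups by bromide with PBr3 gives the conjugated primary dibromide, the thermodynamically preferred allylic isomer.

Step 8
Reactants: 13 C10 dibromide
Product: 14 tetraethyl [(2E,4E,6E)-2,7-dimethylocta-2,4,6-triene-1,8-diyl]bis(phosphonate)
Conditions: P(OEt)3, toluene, 90 °C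
Reagents that add atoms: triethyl phosphite, CCOP(OCC)OCC
Why: Michaelis–Arbuzov reaction of the allylic dibromide with triethyl phosphite installs both phosphonate groups at the primary carbons.

Step 9
Reactants: 14 C10 bis-phosphonate; 10 ε-C15 dienal
Product: 16 diethyl [(2E,4E,6E,8E,10E,12E)-2,7,11-trimethyl-13-[(1R)-2,6,6-trimethylcyclohex-2-en-1-yl]trideca-2,4,6,8,10,12-hexaen-1-yl]phosphonate, via potassium phosphonate carbanion 15 (not isolated)
Conditions: 14 (3 equiv), KOtBu (1 equiv), THF, −30 °C; then 10, −30 °C → rt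
Reagents that add atoms: none
Why: Horner–Wadsworth–Emmons olefination of the mono-anion of the bis-phosphonate (used in excess to suppress double olefination) with the dienal forms C11′=C12′ with E selectivity and leaves the second phosphonate for step 20.

Step 10
Reactants: 17 β-cyclocitral (2,6,6-trimethylcyclohex-1-ene-1-carbaldehyde)
Product: 18 β-cyclogeraniol ((2,6,6-trimethylcyclohex-1-en-1-yl)methanol)
Conditions: NaBH4, MeOH, 0 °C
Reagents that add atoms: none
Why: Borohydride 1,2-reduction of the hindered conjugated aldehyde (carbonyl reduction) gives the tetrasubstituted allylic alcohol needed for directed epoxidation.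

Step 11
Reactants: 18 β-cyclogeraniol
Product: 19 [(1R,6R)-2,2,6-trimethyl-7-oxabicyclo[4.1.0]heptan-1-yl]methanol
Conditions: Ti(OiPr)4, D-(−)-diethyl tartrate, t-BuOOH, 4 Å MS, CH2Cl2, −20 °C
Reagents that add atoms: tert-butyl hydroperoxide, CC(C)(C)OO
Why: Sharpless asymmetric epoxidation: the titanium–tartrate complex bound to the allylic hydroxyl delivers oxygen to one face of the C5=C6 alkene, and D-(−)-diethyl tartrate (the antipode that converts geraniol into its 2R,3R epoxide) sets C5 as R together with C6.

Step 12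
Reactants: 19 epoxy alcohol
Product: 20 (1S,6R)-2,2,6-trimethyl-7-oxabicyclo[4.1.0]heptane-1-carbaldehyde
Conditions: TPAP (5 mol %), NMO, 4 Å MS, CH2Cl2, rt
Reagents that add atoms: none
Why: Ley–Griffith oxidation (catalytic TPAP with NMO) converts the neopentyl-type primary alcohol into the non-enolisable aldehyde under neutral conditions that spare the acid-sensitive tetrasubstituted epoxide.

Step 13
Reactants: 20 epoxy aldehyde
Product: 21 (1R,6R)-1-ethynyl-2,2,6-trimethyl-7-oxabicyclo[4.1.0]heptane
Conditions: dimethyl (1-diazo-2-oxopropyl)phosphonate, K2CO3, MeOH, 0 °C → rt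
Reagents that add atoms: dimethyl (1-diazo-2-oxopropyl)phosphonate, COP(=O)(OC)C(=[N+]=[N-])C(C)=O
Why: Seyferth–Gilbert homologation with the Ohira–Bestmann reagent turns the aldehyde into the terminal alkyne (C8) under mild carbonate conditions that the hindered epoxide and the quaternary C6 tolerate.

Step 14
Reactants: 22 but-2-yn-1-ol
Product: 23 tert-butyl(but-2-yn-1-yloxy)dimethylsilane
Conditions: TBSCl, imidazole, CH2Cl2, rt
Reagents that add atoms: tert-butyldimethylsilyl chloride, CC(C)(C)[Si](C)(C)Cl
Why: Silylation of the primary alcohol (silyl ether protection) masks the hydroxyl for the organometallic steps.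

Step 15
Reactants: 23 silyl ether of but-2-yn-1-ol
Product: 25 tert-butyl{[(2E)-3-iodobut-2-en-1-yl]oxy}dimethylsilane, via alkenylzirconocene chloride 24 (not isolated)
Conditions: Cp2Zr(H)Cl (excess), THF, 50 °C; then I2, 0 °C
Reagents that add atoms: iodine, II
Why: Hydrozirconation with Cp2Zr(H)Cl is a syn addition that, after equilibration with excess reagent, places zirconium on the less hindered methyl-bearing alkyne carbon, and iodinolysis with retention gives the E vinyl iodide.

Step 16
Reactants: 21 alkynyl epoxide; 25 E vinyl iodide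
Product: 28 (1R)-allenol of S axial configuration: (1R)-2-[(3E)-5-{[tert-butyl(dimethyl)silyl]oxy}-3-methylpenta-1,3-dien-1-ylidene]-1,3,3-trimethylcyclohexan-1-ol, via alkenyllithium 26 (not isolated), via alkenylmagnesium bromide 27 (not isolated)
Conditions: 25, t-BuLi (2 equiv), Et2O, −78 °C; MgBr2·OEt2; then 21, Fe(acac)3 (5 mol %), toluene–Et2O, −5 °C
Reagents that add atoms: none
Why: Iodine–lithium exchange and transmetalation give the alkenyl Grignard reagent with retention of the E geometry, and its iron-catalysed SN2′ opening of the alkynyl epoxide delivers C9 to C8 on the side of the departing C6–O bond (syn course, through iron bound to the epoxide oxygen), so that the epoxide configuration becomes the S allene axis while the C5–O bond is kept.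

Step 17
Reactants: 28 allenol
Product: 29 tert-butyl{[(2E)-3-[(2R,7aR)-4,4,7a-trimethyl-2,4,5,6,7,7a-hexahydro-1-benzofuran-2-yl]but-2-en-1-yl]oxy}dimethylsilane
Conditions: AgNO3 (0.5 equiv), CaCO3, acetone–H2O, rt, dark
Reagents that add atoms: none
Why: Silver(I)-catalysed 5-endo cycloisomerisation of the α-hydroxyallene: the C5 hydroxyl attacks C8 in the plane of the silver-bound C7=C8 bond, which transfers the allene axis to the C8 centre (R, side chain trans to the C5 methyl group) and leaves C6=C7 as the ring alkene.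

Step 18
Reactants: 29 furanoid silyl ether
Product: 30 (2E)-3-[(2R,7aR)-4,4,7a-trimethyl-2,4,5,6,7,7a-hexahydro-1-benzofuran-2-yl]but-2-en-1-ol
Conditions: TBAF, THF, 0 °C
Reagents that add atoms: none
Why: Fluoride cleavage of the silyl ether (desilylation) under non-acidic conditions frees the allylic alcohol without risk to the acid-labile C8–O bond.

Step 19
Reactants: 30 furanoid C15 alcohol
Product: 31 (2E)-3-[(2R,7aR)-4,4,7a-trimethyl-2,4,5,6,7,7a-hexahydro-1-benzofuran-2-yl]but-2-enal
Conditions: MnO2, CH2Cl2, rt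
Reagents that add atoms: none
Why: Manganese dioxide oxidises only the allylic alcohol to the enal (allylic oxidation) at neutral pH, so C8 is not epimerised.

Step 20
Reactants: 16 C25 phosphonate; 31 furanoid C15 enal
Product: 33 (5R,8R,6′R)-5,8-epoxy-5,8-dihydro-β,ε-carotene (target), via potassium C25 phosphonate carbanion 32 (not isolated)
Conditions: 16, KOtBu (1.0 equiv), THF, −78 °C; then 31, −78 → 0 °C, dark
Reagents that add atoms: none
Why: Horner–Wadsworth–Emmons olefination of the preformed polyenyl phosphonate anion with the enal forms C11=C12 with E selectivity and completes the C40 chain; with no free base present the C8–H of 31 and the C6′–H are not deprotonated, so no stereocentre is touched.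

Compound list
1 | geranyl bromide | CC(C)=CCC/C(C)=C/CBr | starting material
2 | sodium benzenesulfinate | [Na+].[O-]S(=O)c1ccccc1 | starting material
3 | geranyl phenyl sulfone | CC(C)=CCC/C(C)=C/CS(=O)(=O)c1ccccc1 | intermediate
4 | (R)-α-cyclogeranyl phenyl sulfone | CC1=CCCC(C)(C)[C@H]1CS(=O)(=O)c1ccccc1 | intermediate
5 | (2E)-4,4-dimethoxy-2-methylbut-2-enal | O=C/C(C)=C/C(OC)OC | starting material
6 | lithiated sulfone (C7′ carbanion of 4, lithium salt) | CC1=CCCC(C)(C)[C@H]1[CH-]S(=O)(=O)c1ccccc1.[Li+] | intermediate (not isolated)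
7 | lithium alkoxide of the β-hydroxy sulfone (C7′/C8′ diastereomer mixture) | CC1=CCCC(C)(C)[C@H]1C(S(=O)(=O)c1ccccc1)C([O-])/C(C)=C/C(OC)OC.[Li+] | intermediate (not isolated)
8 | (3E)-5,5-dimethoxy-3-methyl-1-(phenylsulfonyl)-1-[(1R)-2,6,6-trimethylcyclohex-2-en-1-yl]pent-3-en-2-yl acetate | CC1=CCCC(C)(C)[C@H]1C(S(=O)(=O)c1ccccc1)C(OC(C)=O)/C(C)=C/C(OC)OC | intermediate
9 | (6R)-6-[(1E,3E)-5,5-dimethoxy-3-methylpenta-1,3-dien-1-yl]-1,5,5-trimethylcyclohex-1-ene | CC1=CCCC(C)(C)[C@H]1/C=C/C(C)=C/C(OC)OC | intermediate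
10 | (2E,4E)-3-methyl-5-[(1R)-2,6,6-trimethylcyclohex-2-en-1-yl]penta-2,4-dienal | CC1=CCCC(C)(C)[C@H]1/C=C/C(C)=C/C=O | intermediate
11 | (2E,4E,6E)-2,7-dimethylocta-2,4,6-trienedial | O=C/C(C)=C/C=C/C=C(C)/C=O | starting material
12 | (2E,4E,6E)-2,7-dimethylocta-2,4,6-triene-1,8-diol | OC/C(C)=C/C=C/C=C(C)/CO | intermediate
13 | (2E,4E,6E)-1,8-dibromo-2,7-dimethylocta-2,4,6-triene | BrC/C(C)=C/C=C/C=C(C)/CBr | intermediate
14 | tetraethyl [(2E,4E,6E)-2,7-dimethylocta-2,4,6-triene-1,8-diyl]bis(phosphonate) | CCOP(=O)(OCC)C/C(C)=C/C=C/C=C(C)/CP(=O)(OCC)OCC | intermediate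
15 | potassium salt of the mono-carbanion of 14 | CCOP(=O)(OCC)[CH-]/C(C)=C/C=C/C=C(C)/CP(=O)(OCC)OCC.[K+] | intermediate (not isolated)
16 | diethyl [(2E,4E,6E,8E,10E,12E)-2,7,11-trimethyl-13-[(1R)-2,6,6-trimethylcyclohex-2-en-1-yl]trideca-2,4,6,8,10,12-hexaen-1-yl]phosphonate | CC1=CCCC(C)(C)[C@H]1/C=C/C(C)=C/C=C/C(C)=C/C=C/C=C(C)/CP(=O)(OCC)OCC | intermediate
17 | β-cyclocitral | CC1=C(C=O)C(C)(C)CCC1 | starting material
18 | β-cyclogeraniol | CC1=C(CO)C(C)(C)CCC1 | intermediate
19 | [(1R,6R)-2,2,6-trimethyl-7-oxabicyclo[4.1.0]heptan-1-yl]methanol | OC[C@@]12O[C@]1(C)CCCC2(C)C | intermediate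
20 | (1S,6R)-2,2,6-trimethyl-7-oxabicyclo[4.1.0]heptane-1-carbaldehyde | O=C[C@@]12O[C@]1(C)CCCC2(C)C | intermediate
21 | (1R,6R)-1-ethynyl-2,2,6-trimethyl-7-oxabicyclo[4.1.0]heptane | C#C[C@@]12O[C@]1(C)CCCC2(C)C | intermediate
22 | but-2-yn-1-ol | CC#CCO | starting material
23 | tert-butyl(but-2-yn-1-yloxy)dimethylsilane | CC#CCO[Si](C)(C)C(C)(C)C | intermediate
24 | chlorobis(cyclopentadienyl)[(2E)-4-{[tert-butyl(dimethyl)silyl]oxy}but-2-en-2-yl]zirconium | CC(C)(C)[Si](C)(C)OC/C=C(\C)[Zr](Cl)(C1C=CC=C1)C1C=CC=C1 | intermediate (not isolated)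
25 | tert-butyl{[(2E)-3-iodobut-2-en-1-yl]oxy}dimethylsilane | CC(C)(C)[Si](C)(C)OC/C=C(\C)I | intermediate
26 | [(2Z)-4-{[tert-butyl(dimethyl)silyl]oxy}but-2-en-2-yl]lithium | CC(C)(C)[Si](C)(C)OC/C=C(\C)[Li] | intermediate (not isolated)
27 | [(2E)-4-{[tert-butyl(dimethyl)silyl]oxy}but-2-en-2-yl]magnesium bromide | CC(C)(C)[Si](C)(C)OC/C=C(\C)[Mg]Br | intermediate (not isolated)
28 | (1R)-2-[(3E)-5-{[tert-butyl(dimethyl)silyl]oxy}-3-methylpenta-1,3-dien-1-ylidene]-1,3,3-trimethylcyclohexan-1-ol, allene axis C6=C7=C8 of S configuration (viewed from C6 towards C8 with C5 on the right, C9 points down) | C[C@@]1(O)CCCC(C)(C)C1=[C@]=C/C(C)=C/CO[Si](C)(C)C(C)(C)C | intermediate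
29 | tert-butyl{[(2E)-3-[(2R,7aR)-4,4,7a-trimethyl-2,4,5,6,7,7a-hexahydro-1-benzofuran-2-yl]but-2-en-1-yl]oxy}dimethylsilane | CC(C)(C)[Si](C)(C)OC/C=C(\C)[C@H]1C=C2C(C)(C)CCC[C@@]2(C)O1 | intermediate
30 | (2E)-3-[(2R,7aR)-4,4,7a-trimethyl-2,4,5,6,7,7a-hexahydro-1-benzofuran-2-yl]but-2-en-1-ol | OC/C=C(\C)[C@H]1C=C2C(C)(C)CCC[C@@]2(C)O1 | intermediate
31 | (2E)-3-[(2R,7aR)-4,4,7a-trimethyl-2,4,5,6,7,7a-hexahydro-1-benzofuran-2-yl]but-2-enal | O=C/C=C(\C)[C@H]1C=C2C(C)(C)CCC[C@@]2(C)O1 | intermediate
32 | potassium salt of the C12 carbanion of 16 | CC1=CCCC(C)(C)[C@H]1/C=C/C(C)=C/C=C/C(C)=C/C=C/C=C(C)/[CH-]P(=O)(OCC)OCC.[K+] | intermediate (not isolated)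
33 | (5R,8R,6′R)-5,8-epoxy-5,8-dihydro-β,ε-carotene | CC1=CCCC(C)(C)[C@H]1/C=C/C(C)=C/C=C/C(C)=C/C=C/C=C(C)/C=C/C=C(\C)[C@H]1C=C2C(C)(C)CCC[C@@]2(C)O1 | target

Total step count: 20. Longest linear sequence: 9 steps (17 → 33: steps 10, 11, 12, 13, 16, 17, 18, 19, 20).

Steps most likely to fail

Step 2 (the proposed method). The enantioface discrimination may be weak because no internal nucleophile fixes the fold; proton loss may go towards the tetrasubstituted or the exocyclic alkene; and re-protonation of the product may erase C6′. Fallback with known chemistry, setting out from 3 and returning at 4: 3 is cyclised with an achiral acid (concentrated H2SO4 in acetic acid, 0 °C), the established cyclisation of this sulfone, to racemic α-cyclogeranyl phenyl sulfone F1, which is freed from the β-isomer by crystallisation; preparative chromatography on a polysaccharide-based chiral stationary phase then delivers the R antipode, which is 4.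

Step 16. The Grignard reagent may metalate the terminal alkyne instead of adding, or part of the material may react by anti delivery, so that the allene axis and with it C8 are only partly controlled. Fallback, setting out from 20 and returning at 30: Horner–Wadsworth–Emmons reaction of 20 with triethyl 3-methyl-4-phosphonocrotonate (NaH, THF) should give ethyl (2E,4E)-3-methyl-5-[(1S,6R)-2,2,6-trimethyl-7-oxabicyclo[4.1.0]heptan-1-yl]penta-2,4-dienoate F2. The classical acid-induced rearrangement of a 5,6-epoxide to the 5,8-furanoid (trace HCl in CHCl3) keeps the C5–O bond and gives ethyl (2E)-3-[(2R,7aR)-4,4,7a-trimethyl-2,4,5,6,7,7a-hexahydro-1-benzofuran-2-yl]but-2-enoate F3 together with its C8 epimer ethyl (2E)-3-[(2S,7aR)-4,4,7a-trimethyl-2,4,5,6,7,7a-hexahydro-1-benzofuran-2-yl]but-2-enoate F4. The two are separated by chromatography (F4 can be re-equilibrated with acid), and DIBAL-H reduction of F3 gives 30.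

Step 20. The basic phosphonate anion may epimerise C8 through the dienolate of the γ-alkoxy enal, and Z isomers may form at C11=C12. Fallback, setting out from 12 and 10 and returning at 33: 12 with triphenylphosphine hydrobromide gives [(2E,4E,6E)-2,7-dimethylocta-2,4,6-triene-1,8-diyl]bis(triphenylphosphonium) dibromide F5. Wittig reaction of its mono-ylide (NaOMe, 1 equiv, CH2Cl2) with 10 gives triphenyl[(2E,4E,6E,8E,10E,12E)-2,7,11-trimethyl-13-[(1R)-2,6,6-trimethylcyclohex-2-en-1-yl]trideca-2,4,6,8,10,12-hexaen-1-yl]phosphonium bromide F6. Wittig olefination of F6 with 31 in 1,2-epoxybutane, where the epoxide takes up HBr so that no free base is present, followed by thermal Z→E equilibration in heptane, should give 33.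

Further compounds
F1 | step 2 | racemic α-cyclogeranyl phenyl sulfone | CC1=CCCC(C)(C)C1CS(=O)(=O)c1ccccc1
F2 | step 16 | ethyl (2E,4E)-3-methyl-5-[(1S,6R)-2,2,6-trimethyl-7-oxabicyclo[4.1.0]heptan-1-yl]penta-2,4-dienoate | CCOC(=O)/C=C(C)/C=C/[C@@]12O[C@]1(C)CCCC2(C)C
F3 | step 16 | ethyl (2E)-3-[(2R,7aR)-4,4,7a-trimethyl-2,4,5,6,7,7a-hexahydro-1-benzofuran-2-yl]but-2-enoate | CCOC(=O)/C=C(\C)[C@H]1C=C2C(C)(C)CCC[C@@]2(C)O1
F4 | step 16 | ethyl (2E)-3-[(2S,7aR)-4,4,7a-trimethyl-2,4,5,6,7,7a-hexahydro-1-benzofuran-2-yl]but-2-enoate | CCOC(=O)/C=C(\C)[C@@H]1C=C2C(C)(C)CCC[C@@]2(C)O1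
F5 | step 20 | [(2E,4E,6E)-2,7-dimethylocta-2,4,6-triene-1,8-diyl]bis(triphenylphosphonium) dibromide | c1ccccc1[P+](c1ccccc1)(c1ccccc1)C/C(C)=C/C=C/C=C(C)/C[P+](c1ccccc1)(c1ccccc1)c1ccccc1.[Br-].[Br-]
F6 | step 20 | triphenyl[(2E,4E,6E,8E,10E,12E)-2,7,11-trimethyl-13-[(1R)-2,6,6-trimethylcyclohex-2-en-1-yl]trideca-2,4,6,8,10,12-hexaen-1-yl]phosphonium bromide | CC1=CCCC(C)(C)[C@H]1/C=C/C(C)=C/C=C/C(C)=C/C=C/C=C(C)/C[P+](c1ccccc1)(c1ccccc1)c1ccccc1.[Br-]
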